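All runs were computed from invented constants; scatter was added.

Substrate is the easy species to read, because its curve in each earlier run needs only two points for a rate, and the flasks asked about differ in how things go in.

| flask | substrate | partner | remark | time |
|---|---|---|---|---|
| Wednesday's | 0.020 M | 1.5 equiv | run made earlier |  |
| Tuesday's | 0.028 M | 1.5 equiv | run made earlier |  |
| Thursday's | 0.044 M | 1.5 equiv | run made earlier |  |
| summer | 0.020 M (fed, over 5.0 min) | 1.50 equiv | all else is in the flask from the start; the feed brings no volume worth counting | 8.0 min |
| winter | 0.020 M | 1.50 equiv | everything together at the start | 8.0 min |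
| midnight | 0.020 M | 1.50 equiv (fed, over 5.0 min) | all else is in the flask from the start; the feed brings no volume worth counting | 8.0 min |
| spring | 0.020 M | 1.50 equiv (in portions, 5, over 5.0 min) | first portion at the start, last at 5.0 min | 8.0 min |

| run | time / min | target / % | substrate / % |
|---|---|---|---|
| Wednesday's | 1.00 | 20.5 | 54.3 |
| Wednesday's | 2.50 | 52.2 | 21.0 |
| Wednesday's | 3.00 | 57.7 | 16.1 |
| Wednesday's | 5.00 | 72.5 | 4.9 |
| Wednesday's | 6.00 | 75.8 | 1.7 |
| Wednesday's | 8.00 | 79.6 | 3.9 |
| Tuesday's | 0.667 | 13.9 | 63.6 |
| Tuesday's | 1.00 | 22.2 | 52.3 |
| Tuesday's | 1.33 | 30.2 | 41.6 |
| Tuesday's | 2.50 | 49.1 | 20.4 |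
| Tuesday's | 3.00 | 55.8 | 14.0 |
| Tuesday's | 5.00 | 70.7 | 5.1 |
| Tuesday's | 8.00 | 73.2 | 0 |
| Thursday's | 1.00 | 19.3 | 51.9 |
| Thursday's | 2.50 | 46.2 | 18.8 |
| Thursday's | 3.00 | 49.8 | 14.5 |
| Thursday's | 5.00 | 62.7 | 5.7 |
| Thursday's | 6.00 | 66.2 | 1.0 |
| Thursday's | 8.00 | 68.1 | 0 |

(standard deviation of a reading: 1 percentage point)

- what was read earlier has a scatter of 1 percentage point, one standard deviation

- the best flask by amount of target, in percent of the substrate charged; "all alike" if 1.5 percentage points covers them all (summer / winter / midnight / spring / all alike)
- amount of target at the end, in percent of the substrate charged, summer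
- amount of target at the end, in percent of the substrate charged, winter
- amount of target at the end, in percent of the substrate charged, midnight
- amount of target at the end, in percent of the substrate charged, spring

From each run I take the rate constant of substrate between its readings at 1.00 min and 5.00 min, and the share missing at the last reading, which is neither target nor substrate.

| run | c(substrate) | rate constant | missing share |
|---|---|---|---|
| Wednesday's | 0.020 M | 0.601 /min | 16.5% |
| Tuesday's | 0.028 M | 0.582 /min | 26.8% |
| Thursday's | 0.044 M | 0.552 /min | 31.9% |

Reading down the rate column, the constant barely moves while c(substrate) grows by a factor of 2.20, so I treat substrate as first order and keep Wednesday's value, since that run has summer's charge. Reading down the last column, the missing share is larger at Thursday's concentration than at Wednesday's, so a flask that keeps c(substrate) low should lose less.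

Now the end state and its approach. A steady feed holds, as it stops, the fraction 31.6% of the charge as unreacted substrate, and that pool then decays for the remaining time. What stands at the reading is the lag, 5.21%: the share of a fed charge still unreacted as substrate at the time of reading. Summer's target should therefore lie below 94.8%, and above 78.3% if its missing share stays under Wednesday's. I take the middle, 86.5%. The lag says nothing on midnight and spring, where substrate goes in at the start.

The forecast gives 80% for summer, under my figure, 80% for winter, 79.5% for midnight and 80% for spring, and so all alike: “all four flasks come out about alike”.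

The best flask is summer, with summer at 87.2%, winter at 79.4%, midnight at 51.9% and spring at 50.9%, so midnight stands 28 percentage points under the forecast.

    partner → second intermediate (k = 0.0280 /s)
    open intermediate + second intermediate → target (k = 2.20 /M/s)
    substrate ⇌ open intermediate (K = 2.10, k = 0.0120 /s)
    partner ⇌ dormant form (K = 0.260, k = 0.0290 /s)
    2 open intermediate → homo product (k = 0.0690 /M/s)
    partner + target → over-reaction product (k = 1.70 /M/s)

At 8.00 min summer holds 5.34% substrate beside my lag of 5.21%, while partner stands at 0% of its charge and second intermediate at 0.0109 M. Summer's target, the lag and 2.86% open intermediate add up to 95.3%. The same reckoning on the neighbouring flask, summer left until 30 min, gives a lag of <0.001%, and that flask holds 0% substrate, 0% open intermediate and 95.4% target.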